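## Structural features

The target is a lignan lactone: one γ-butyrolactone ring (O1, C2 carbonyl, C3, C4, C5) carrying an exocyclic E-configured 4-hydroxy-3-methoxybenzylidene group on C3 and a 3,4-dimethoxybenzyl (veratryl) group on C4. The two arenes are not joined to each other; each is tied to the lactone through one carbon. C4 (R) is the only stereocentre, so nothing can be relayed from a neighbour; it is flanked by the sp2 carbon C3, the oxymethylene C5 and the veratryl CH2. The C4–H bond is allylic and vinylogously acidic (γ to the carbonyl), so base can pull the exocyclic double bond into the ring and erase the stereocentre. The benzylidene lactone is also a Michael acceptor, the free guaiacyl phenol is sensitive to oxidants, and the electron-rich cinnamyl-type C2–O bond of open-chain precursors ionises easily in acid. The real difficulty is to set an isolated stereocentre in the absolute sense next to a geometrically defined trisubstituted alkene, and then to reach the lactone without enolising conditions. The key step exploits the position of C4 between sp2 C3 and the veratryl CH2. This is the pattern of the boron-bearing carbon of a vinylboron unit that has received an alkenyl group on one carbon and an aryl group on the other, and the C–B bond left on C4 is the handle for C5.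

## Logic of the disconnections

21 back to 20. Only the phenolic O–Si bond is cut. Keeping the phenol silylated to the end removes the acidic O–H from every organometallic step and shields the guaiacyl ring from MnO2. The forward step must use a buffered fluoride source, because the C4–H of 21 is vinylogously acidic.

20 back to 17. The acyl C2–O1 bond is cut and C2 is lowered from the acid to the alcohol level, which opens the lactone to a 1,4-diol. The cut is made here because C2 in 17 is allylic and conjugated to the arene whereas C5 is an ordinary primary carbinol, so one oxidant can tell them apart. The gain is that ring, carbonyl and acceptor alkene all arise late from an unreactive diol. The forward step must oxidise C2 first (through 18 and 19) and must leave the C5 hydroxyl alone, since the reverse order would give the regioisomeric lactone.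

17 back to 16. Only the alkyl O–Si bond at C2 is cut. The gain is that the allylic oxygen stays masked through the organolithium and boron chemistry. The forward step must cleave the alkyl silyl ether in the presence of the aryl one without ionising the C2–O bond.

16 back to 13. The C4–C5 and C5–O bonds are cut: C5 is treated as a CH2 unit inserted into a C4–B bond (14, then 15) and then oxidised. This removes the only skeletal carbon that does not belong to one of the three coupling partners and leaves boron on the stereocentre. The forward step needs a single insertion with retention at C4 and an oxidation mild enough for the aryl silyl ether.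

13 back to 7, 10 and 9. Two bonds at the two carbons of a former vinyl group are cut together: C3–C4 and the CH2–aryl bond. The cut is made here because C4 is the boron-bearing carbon of 10 after an alkenyl group (from 7, via 11 and 12) has shifted onto it while the terminal carbon is arylated by 9. The gain is large: the stereocentre and the whole carbon skeleton except C5 come from three achiral pieces in one operation, with the E alkene carried in unchanged. The forward step demands that palladium bind the vinyl group of 12 and not the trisubstituted alkenyl group, that the metallate shift outrun direct transfer of either alkenyl group to palladium, that the ligand choose one face of the vinyl group, and that 11 keep its geometry.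

7 back to 6, 4, 2, 3 and 1. The alkyl O–Si bond, then the oxidation level of C2 (through 5), then the C=C bond between the benzylidene carbon and C3, then the aryl O–Si bond are cut. The Wittig cut is chosen because the bromine that later becomes lithium arrives on the ylide carbon of 3, so one step fixes both the alkene geometry and the position of the future metal. The forward steps demand Z selectivity in the olefination and a 1,2-reduction that leaves the vinylic bromide alone.

9 back to 8. The aryl O–S bond is cut; the triflate is needed so that the arylpalladium species in the key step is cationic.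

## Other disconnections considered

Alternative 1: The cut is inside the ring at C3–C4 and O1–C5, and the benzylidene C=C bond is cut separately.
- Forward key step: dichloroketene A3 (from trichloroacetyl chloride and zinc–copper couple) would acylate the sulfoxide oxygen of the enantiopure alkenyl sulfoxide A2. A [3,3] shift would then form C3–C4, and the carboxylate would close onto the thionium carbon to give the dichloro thio-lactone A1.
- In its favour: the configuration at C4 would be relayed from sulfur through an ordered six-membered transition state, so it rests on a stereospecific rearrangement and not on a catalyst whose selectivity has to be found. A chair with an equatorial tolyl group suggests that the (S)-sulfoxide of E geometry is the one leading to (4R). Ring formation and the C4 stereocentre come in one step.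
- Against it here: two chlorines and the arylthio group must be reduced away afterwards (zinc/AcOH, then Bu3SnH/AIBN), and the source of chirality is stoichiometric. The benzylidene would have to be added last by aldol condensation with 2 to reach 20, which puts a base-mediated dehydration on a skeleton whose double bond can slip into the ring and leaves the E geometry to thermodynamic control.
- Comparison: on predictability of the absolute configuration this alternative is the better one. On step count the two are about equal. The chosen plan is better in atom economy and in fixing the alkene geometry by a Wittig reaction before C4 exists.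

Alternative 2: The cut is at C2–C3 and C2–O1; the carbonyl carbon is removed as carbon monoxide A6, leaving the homopropargylic alcohol A5.
- Forward key step: PdCl2(PPh3)2/SnCl2 under A6 would convert A5 into the silyl ether A4 through an alkoxycarbonylpalladium species that adds syn across the alkyne in the 5-exo sense, followed by protonation of the alkenyl–palladium bond. Syn addition places the aryl group trans to the carbonyl, which is the E geometry.
- In its favour: ring, carbonyl and alkene geometry would be formed together under neutral conditions, with one desilylation left and no exposure of the product to base. In fixing the geometry by mechanism it is the equal of the chosen plan, and in the brevity and mildness of the end game it is the better.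
- Against it here: the step does not create C4. A5 must already hold the stereocentre, at a propargylic carbon, so the asymmetric problem is moved into the preparation of A5 (auxiliary-based alkylation and alkyne construction), probably at a cost of as many steps as the chosen route needs to reach 13. Pressurised CO is also required.
- Comparison: structurally the same ring atoms are assembled. Mechanistically it is a migratory insertion in place of a metallate shift. In step economy it is shorter after the key step and longer before it, and the stereocentre is paid for with stoichiometric chirality, whereas the chosen key step makes it catalytically.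

Alternative 3: The cut is at C3–C4 of the ring, with the benzylidene again cut separately.
- Forward key step: Rh2(4R-MPPIM)4 would decompose the diazoacetate A8, and the rhodium carbene would insert into the homobenzylic C–H bond to give the lactone A7, closing the ring and setting C4.
- In its favour: the step is catalytic and enantioselective and builds ring and stereocentre at once. A8 is about two steps from a commercial 3-arylpropanol, and insertions of 3-arylpropyl diazoacetates with this catalyst class are established chemistry. On step economy and on precedent this alternative is the better plan (about seven steps against ten).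
- Against it here: A7 lacks the benzylidene, so an aldol condensation with 2 would be needed to reach 20, with the same base exposure and thermodynamic control of geometry as in Alternative 1. A diazo compound must be handled, and insertion at other C–H bonds or addition to the electron-rich veratryl ring has to be suppressed by the carboxamidate ligand.
- Comparison: the chosen plan is longer and relies on a migrating group that is untested in this coupling. What it offers in return is that the alkene geometry is installed stereospecifically and that the finished benzylidene lactone never meets an enolising base.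

Key step: step 6

Conventions and assumptions:
- Lactone numbering (O1, C2 carbonyl, C3, C4, C5) is used for the corresponding atoms of all open-chain compounds.
- Compound 3 is taken to be a purchasable Wittig reagent.
- The (Sp,Sp) enantiomer of the Mandyphos ligand is expected to give (R)-13 by analogy with the facial preference of this ligand class. The configuration of 13 would be confirmed on a sample (oxidation to the allylic alcohol, Mosher ester analysis), and the antipodal ligand would be used if the sense proved opposite.
- Descriptor check: 7 is Z (aryl cis to bromine) and 13 is (R,E). Because the C4–B bond is replaced by C4–C5 with retention, (R)-13 maps onto (R)-21 although the CIP ranking of the substituents changes.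

## Route

Step 1
Reactants: 1 vanillin
Product: 2 3-methoxy-4-(triisopropylsilyloxy)benzaldehyde
Conditions: TIPSCl (1.1 equiv), imidazole (2 equiv), DMF, rt
Reagents that add atoms: triisopropylsilyl chloride, CC(C)[Si](Cl)(C(C)C)C(C)C
Why: Imidazole-promoted O-silylation of a phenol; the bulky aryl TIPS ether is chosen because it withstands t-BuLi at −78 °C, hydride, weak acid and perborate and is still removed by fluoride.

Step 2
Reactants: 2 3-methoxy-4-(triisopropylsilyloxy)benzaldehyde; 3 ethyl bromo(triphenylphosphoranylidene)acetate
Product: 4 ethyl (Z)-2-bromo-3-[3-methoxy-4-(triisopropylsilyloxy)phenyl]prop-2-enoate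
Conditions: toluene, 80 °C
Reagents that add atoms: none
Why: Wittig olefination with a stabilised α-bromo ylide; reversible addition places the ester trans to the aryl group, which is the Z isomer because bromine outranks the ester carbon. Any minor geometric isomer is removed by chromatography here or after step 3.

Step 3
Reactants: 4 ethyl (Z)-2-bromo-3-[3-methoxy-4-(triisopropylsilyloxy)phenyl]prop-2-enoate
Product: 6 (Z)-2-bromo-3-[3-methoxy-4-(triisopropylsilyloxy)phenyl]prop-2-en-1-ol, via bromoenal 5 (not isolated)
Conditions: i-Bu2AlH (2.3 equiv), CH2Cl2, −78 °C; aq. potassium sodium tartrate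
Reagents that add atoms: none
Why: 1,2-Reduction of a conjugated ester by an electrophilic aluminium hydride through aldehyde 5; at −78 °C the vinylic C–Br bond, the alkene geometry and the aryl silyl ether are left untouched.

Step 4
Reactants: 6 (Z)-2-bromo-3-[3-methoxy-4-(triisopropylsilyloxy)phenyl]prop-2-en-1-ol
Product: 7 (Z)-[2-bromo-3-(3-methoxy-4-triisopropylsilyloxyphenyl)allyloxy](tert-butyl)dimethylsilane
Conditions: TBSCl (1.2 equiv), imidazole (2 equiv), CH2Cl2, 0 °C → rt
Reagents that add atoms: tert-butyldimethylsilyl chloride, CC(C)(C)[Si](C)(C)Cl
Why: O-Silylation of a primary allylic alcohol; the alkyl TBS ether tolerates t-BuLi at −78 °C and the boron chemistry, and weak acid can later remove it while the aryl TIPS ether stays.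

Step 5
Reactants: 8 3,4-dimethoxyphenol
Product: 9 3,4-dimethoxyphenyl trifluoromethanesulfonate
Conditions: Tf2O (1.1 equiv), pyridine (2 equiv), CH2Cl2, 0 °C
Reagents that add atoms: trifluoromethanesulfonic anhydride, O=S(=O)(OS(=O)(=O)C(F)(F)F)C(F)(F)F
Why: O-Sulfonylation of a phenol; the triflate is required because its non-coordinating anion leaves the arylpalladium intermediate of step 6 cationic.

Step 6
Reactants: 7 (Z)-[2-bromo-3-(3-methoxy-4-triisopropylsilyloxyphenyl)allyloxy](tert-butyl)dimethylsilane; 10 vinylboronic acid pinacol ester; 9 3,4-dimethoxyphenyl trifluoromethanesulfonate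
Product: 13 tert-butyl{[(2E,3R)-4-(3,4-dimethoxyphenyl)-2-[3-methoxy-4-(triisopropylsilyloxy)benzylidene]-3-(4,4,5,5-tetramethyl-1,3,2-dioxaborolan-2-yl)butyl]oxy}dimethylsilane, via alkenyllithium 11 (not isolated), via lithium bis(alkenyl)boronate 12 (not isolated)
Conditions: t-BuLi (2.0 equiv), Et2O, −78 °C; 10, −78 °C → rt; solvent swap to THF; 9 (1.1 equiv), Pd(OAc)2 (2 mol%), (Sp,Sp)-Mandyphos (2.4 mol%), KOTf (2 equiv), 60 °C
Reagents that add atoms: none
Why: Bromine–lithium exchange at −78 °C gives alkenyllithium 11 with retention, and 11 adds to the empty orbital on boron of 10 to give the bis(alkenyl)boronate 12. Zerovalent palladium, formed from Pd(OAc)2 and the bisphosphine, inserts into the C–O bond of 9 to give a cationic arylpalladium complex (divalent palladium) that binds the unsubstituted vinyl group of 12; this triggers 1,2-migration of the alkenyl group from boron to the internal vinyl carbon anti to the metal (C3–C4), and reductive elimination from the alkyl(aryl)palladium species then forms the CH2–aryl bond and returns zerovalent palladium. The closest known reaction type is the palladium-catalysed enantioselective conjunctive cross-coupling of bis(alkenyl)boronates with aryl triflates, from which this case differs only in its trisubstituted migrating group. No ring is closed. The one new stereocentre, C4, is controlled by the catalyst alone: the chiral pocket of the Mandyphos-bound palladium decides which enantiotopic face of the vinyl group carries the metal and therefore from which face the alkenyl group arrives. The chemoselectivity needed (which alkene binds and which group migrates) is secured by the substrate, because the CH2OTBS and aryl substituents make the trisubstituted alkenyl group a poor ligand for palladium while the bare vinyl group is the only accessible acceptor. The alkene geometry is retained because neither the exchange nor the shift breaks the C=C bond, the migrating sp2 carbon keeping its configuration. KOTf removes the bromide released in the exchange as KBr so that palladium stays cationic, and holding 11 at −78 °C in Et2O until it is trapped suppresses silyl migration from oxygen to carbon.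

Step 7
Reactants: 13 tert-butyl{[(2E,3R)-4-(3,4-dimethoxyphenyl)-2-[3-methoxy-4-(triisopropylsilyloxy)benzylidene]-3-(4,4,5,5-tetramethyl-1,3,2-dioxaborolan-2-yl)butyl]oxy}dimethylsilane
Product: 16 (2R,3E)-3-[(tert-butyldimethylsilyloxy)methyl]-2-(3,4-dimethoxybenzyl)-4-[3-methoxy-4-(triisopropylsilyloxy)phenyl]but-3-en-1-ol, via chloromethylboronate complex 14 (not isolated), via homologated pinacol boronate 15 (not isolated)
Conditions: BrCH2Cl (1.5 equiv), n-BuLi (1.4 equiv), THF, −78 °C → rt; then NaBO3·4H2O (5 equiv), THF/H2O, rt
Reagents that add atoms: bromochloromethane, ClCBr; sodium perborate, [Na+].[O-]OB=O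
Why: Matteson homologation followed by C–B oxidation: LiCH2Cl generated in the presence of 13 adds to boron (14), and on warming the C4 group migrates from boron to the CH2 carbon with loss of chloride and retention at C4 (15). Perborate then converts the primary C–B bond into C–OH; it is chosen over NaOH/H2O2 because it spares the aryl TIPS ether and does not epoxidise the styrene. A 1,3-boron shift in 13 is not expected, since it would break the styrene conjugation.

Step 8
Reactants: 16 (2R,3E)-3-[(tert-butyldimethylsilyloxy)methyl]-2-(3,4-dimethoxybenzyl)-4-[3-methoxy-4-(triisopropylsilyloxy)phenyl]but-3-en-1-ol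
Product: 17 (2R,3E)-2-(3,4-dimethoxybenzyl)-3-[3-methoxy-4-(triisopropylsilyloxy)benzylidene]butane-1,4-diol
Conditions: PPTS (0.2 equiv), MeOH, rt
Reagents that add atoms: none
Why: Acid-catalysed methanolysis of a silyl ether: the alkyl ether oxygen is protonated and desilylated far faster than the aryl ether oxygen, so the primary TBS group is lost and the aryl TIPS group stays. The weak acid PPTS is used so that the cinnamyl-type C2–O bond is not ionised.

Step 9
Reactants: 17 (2R,3E)-2-(3,4-dimethoxybenzyl)-3-[3-methoxy-4-(triisopropylsilyloxy)benzylidene]butane-1,4-diol
Product: 20 (3E,4R)-4-(3,4-dimethoxybenzyl)-3-[3-methoxy-4-(triisopropylsilyloxy)benzylidene]oxolan-2-one, via hydroxy enal 18 (not isolated), via lactol 19 (not isolated)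
Conditions: activated MnO2 (25 equiv), CH2Cl2, rt
Reagents that add atoms: none
Why: MnO2 oxidative lactonisation of a 2-alkylidene-1,4-diol: only the allylic, arene-conjugated C2 alcohol is oxidised, giving enal 18; the C5 hydroxyl adds to give lactol 19, whose allylic hemiacetal C–H is oxidised again to the lactone. The saturated C5 alcohol is inert to MnO2, which fixes the regiochemistry, and no base is present, so C4 and the E alkene are safe.

Step 10
Reactants: 20 (3E,4R)-4-(3,4-dimethoxybenzyl)-3-[3-methoxy-4-(triisopropylsilyloxy)benzylidene]oxolan-2-one
Product: 21 (3E,4R)-4-(3,4-dimethoxybenzyl)-3-(4-hydroxy-3-methoxybenzylidene)oxolan-2-one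
Conditions: Bu4NF (1.1 equiv), AcOH (1.2 equiv), THF, 0 °C
Reagents that add atoms: none
Why: Fluoride-mediated cleavage of an aryl silyl ether (Si–F bond formation with phenoxide as leaving group); acetic acid protonates the phenoxide at once and keeps the medium non-basic, so the γ-acidic C4–H is not removed and the double bond stays exocyclic.

## Compound list

1 | vanillin | COc1cc(C=O)ccc1O | starting material
2 | 3-methoxy-4-(triisopropylsilyloxy)benzaldehyde | COc1cc(C=O)ccc1O[Si](C(C)C)(C(C)C)C(C)C | intermediate
3 | ethyl bromo(triphenylphosphoranylidene)acetate | CCOC(=O)C(Br)=P(c1ccccc1)(c1ccccc1)c1ccccc1 | starting material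
4 | ethyl (Z)-2-bromo-3-[3-methoxy-4-(triisopropylsilyloxy)phenyl]prop-2-enoate | COc1cc(/C=C(/C(=O)OCC)Br)ccc1O[Si](C(C)C)(C(C)C)C(C)C | intermediate
5 | (Z)-2-bromo-3-[3-methoxy-4-(triisopropylsilyloxy)phenyl]prop-2-enal | COc1cc(/C=C(/C=O)Br)ccc1O[Si](C(C)C)(C(C)C)C(C)C | intermediate (not isolated)
6 | (Z)-2-bromo-3-[3-methoxy-4-(triisopropylsilyloxy)phenyl]prop-2-en-1-ol | COc1cc(/C=C(/CO)Br)ccc1O[Si](C(C)C)(C(C)C)C(C)C | intermediate
7 | (Z)-[2-bromo-3-(3-methoxy-4-triisopropylsilyloxyphenyl)allyloxy](tert-butyl)dimethylsilane | COc1cc(/C=C(/CO[Si](C)(C)C(C)(C)C)Br)ccc1O[Si](C(C)C)(C(C)C)C(C)C | intermediate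
8 | 3,4-dimethoxyphenol | COc1ccc(O)cc1OC | starting material
9 | 3,4-dimethoxyphenyl trifluoromethanesulfonate | COc1ccc(OS(=O)(=O)C(F)(F)F)cc1OC | intermediate
10 | vinylboronic acid pinacol ester | C=CB1OC(C)(C)C(C)(C)O1 | starting material
11 | [(E)-3-(tert-butyldimethylsilyloxy)-1-[3-methoxy-4-(triisopropylsilyloxy)phenyl]prop-1-en-2-yl]lithium | COc1cc(/C=C(/CO[Si](C)(C)C(C)(C)C)[Li])ccc1O[Si](C(C)C)(C(C)C)C(C)C | intermediate (not isolated)
12 | lithium [(E)-3-(tert-butyldimethylsilyloxy)-1-[3-methoxy-4-(triisopropylsilyloxy)phenyl]prop-1-en-2-yl](vinyl)(pinacolato)borate | [Li+].COc1cc(/C=C(/CO[Si](C)(C)C(C)(C)C)[B-]2(C=C)OC(C)(C)C(C)(C)O2)ccc1O[Si](C(C)C)(C(C)C)C(C)C | intermediate (not isolated)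
13 | tert-butyl{[(2E,3R)-4-(3,4-dimethoxyphenyl)-2-[3-methoxy-4-(triisopropylsilyloxy)benzylidene]-3-(4,4,5,5-tetramethyl-1,3,2-dioxaborolan-2-yl)butyl]oxy}dimethylsilane | COc1cc(/C=C(/CO[Si](C)(C)C(C)(C)C)[C@H](B2OC(C)(C)C(C)(C)O2)Cc2ccc(OC)c(OC)c2)ccc1O[Si](C(C)C)(C(C)C)C(C)C | intermediate
14 | lithium chloromethyl boronate complex of 13 (C4 configuration as in 13) | [Li+].COc1cc(/C=C(/CO[Si](C)(C)C(C)(C)C)[C@H]([B-]2(CCl)OC(C)(C)C(C)(C)O2)Cc2ccc(OC)c(OC)c2)ccc1O[Si](C(C)C)(C(C)C)C(C)C | intermediate (not isolated)
15 | tert-butyl{[(2E,3R)-3-(3,4-dimethoxybenzyl)-2-[3-methoxy-4-(triisopropylsilyloxy)benzylidene]-4-(4,4,5,5-tetramethyl-1,3,2-dioxaborolan-2-yl)butyl]oxy}dimethylsilane | COc1cc(/C=C(/CO[Si](C)(C)C(C)(C)C)[C@H](CB2OC(C)(C)C(C)(C)O2)Cc2ccc(OC)c(OC)c2)ccc1O[Si](C(C)C)(C(C)C)C(C)C | intermediate (not isolated)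
16 | (2R,3E)-3-[(tert-butyldimethylsilyloxy)methyl]-2-(3,4-dimethoxybenzyl)-4-[3-methoxy-4-(triisopropylsilyloxy)phenyl]but-3-en-1-ol | COc1cc(/C=C(/CO[Si](C)(C)C(C)(C)C)[C@H](CO)Cc2ccc(OC)c(OC)c2)ccc1O[Si](C(C)C)(C(C)C)C(C)C | intermediate
17 | (2R,3E)-2-(3,4-dimethoxybenzyl)-3-[3-methoxy-4-(triisopropylsilyloxy)benzylidene]butane-1,4-diol | COc1cc(/C=C(/CO)[C@H](CO)Cc2ccc(OC)c(OC)c2)ccc1O[Si](C(C)C)(C(C)C)C(C)C | intermediate
18 | (2E,3R)-4-(3,4-dimethoxyphenyl)-3-(hydroxymethyl)-2-[3-methoxy-4-(triisopropylsilyloxy)benzylidene]butanal | COc1cc(/C=C(/C=O)[C@H](CO)Cc2ccc(OC)c(OC)c2)ccc1O[Si](C(C)C)(C(C)C)C(C)C | intermediate (not isolated)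
19 | (3E,4R)-4-(3,4-dimethoxybenzyl)-3-[3-methoxy-4-(triisopropylsilyloxy)benzylidene]oxolan-2-ol (both C2 epimers) | COc1cc(/C=C2/C(O)OC[C@@H]2Cc2ccc(OC)c(OC)c2)ccc1O[Si](C(C)C)(C(C)C)C(C)C | intermediate (not isolated)
20 | (3E,4R)-4-(3,4-dimethoxybenzyl)-3-[3-methoxy-4-(triisopropylsilyloxy)benzylidene]oxolan-2-one | COc1cc(/C=C2/C(=O)OC[C@@H]2Cc2ccc(OC)c(OC)c2)ccc1O[Si](C(C)C)(C(C)C)C(C)C | intermediate
21 | (3E,4R)-4-(3,4-dimethoxybenzyl)-3-(4-hydroxy-3-methoxybenzylidene)oxolan-2-one | COc1cc(/C=C2/C(=O)OC[C@@H]2Cc2ccc(OC)c(OC)c2)ccc1O | target

## Step count and least certain steps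

Total: 10 steps. Longest linear sequence: 9 steps (steps 1–4 and 6–10); step 5 is a one-step branch.

Step 6 (key step).
- What may go wrong: the metallate shift of the hindered trisubstituted alkenyl group may be slow, so that direct transfer of an alkenyl group from boron to palladium (plain cross-coupling) or β-hydride loss takes over. Facial selectivity may be poor with a migrating group this large. If 11 warms before it is trapped, the silyl group can migrate from oxygen to the lithiated carbon.
- Fallback (from 7, back at 13): a lithiation–borylation that sets C4 with a stoichiometric chiral diamine instead of a catalyst.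
  - Bromide 7 would be converted (t-BuLi, Et2O, −78 °C, then 2-isopropoxy-4,4,5,5-tetramethyl-1,3,2-dioxaborolane) into the alkenyl pinacol boronate F1.
  - Commercial 2-(3,4-dimethoxyphenyl)ethanol F2 would be carbamoylated (N,N-diisopropylcarbamoyl chloride, Et3N, toluene, reflux) to 2-(3,4-dimethoxyphenyl)ethyl N,N-diisopropylcarbamate F3.
  - s-BuLi/(−)-sparteine in Et2O at −78 °C would give the configurationally stable (S)-α-lithiated carbamate F4.
  - Addition of F1 would give the boronate complex F5 with retention. Warming (MgBr2·OEt2 if needed) would make the alkenyl group migrate from boron to carbon with loss of the carbamate and inversion, which is expected to give (R)-13.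

Step 7.
- What may go wrong: the primary boronate formed is less hindered than the secondary allylic one consumed, so double insertion can compete while conversion is still incomplete. Partial loss of the aryl silyl group during oxidation is a second risk.
- Fallback (from 13, back at 15): the CH2 group is built in two separate events.
  - Dichloromethyllithium (CH2Cl2, n-BuLi, THF, −100 °C), whose ate complex forms irreversibly, is added to 13 and rearranged with ZnCl2 to the α-chloro boronate F6 (both epimers at the chlorine-bearing carbon, which is of no consequence).
  - LiBHEt3 then replaces chloride by hydride through a second boronate rearrangement. The product is 15, which is oxidised with NaBO3 as in step 7.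
  - F6 cannot insert a second carbon under these conditions.

Step 9.
- What may go wrong: the second oxidation (lactol to lactone) may stall because the activity of MnO2 varies. Long exposure may also cause geometric isomerisation of the alkene.
- Fallback (from 17, back at 20): MnO2 is used only as far as the pair 18/19. The aldehyde is then taken to the acid level by Pinnick oxidation (NaClO2, NaH2PO4, 2-methyl-2-butene, t-BuOH/H2O), giving the hydroxy acid F7. Mild acidification closes F7 to 20 by ordinary lactonisation, so the ring is formed by acyl substitution instead of hemiacetal oxidation.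

Step 10.
- What may go wrong: base-induced migration of the exocyclic double bond into the ring, with loss of the C4 stereocentre, if phenoxide or fluoride is not buffered well enough. Conjugate addition to the acceptor is a lesser risk.
- Fallback (from 17, back at 21): the phenol protection is exchanged before the lactone exists.
  - Bu4NF (THF, 0 °C) on 17 gives the phenolic diol F8.
  - Allyl bromide/K2CO3 in acetone alkylates only the phenol, giving the allyl ether F9.
  - MnO2 (as in step 9) gives the O-allyl lactone F10.
  - Pd(PPh3)4 (cat.) with N-methylaniline in THF at rt removes the allyl group under neutral conditions to give 21.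

## Further compounds

F1 | step 6 | 2-[(E)-3-(tert-butyldimethylsilyloxy)-1-[3-methoxy-4-(triisopropylsilyloxy)phenyl]prop-1-en-2-yl]-4,4,5,5-tetramethyl-1,3,2-dioxaborolane | COc1cc(/C=C(/CO[Si](C)(C)C(C)(C)C)B2OC(C)(C)C(C)(C)O2)ccc1O[Si](C(C)C)(C(C)C)C(C)C
F2 | step 6 | 2-(3,4-dimethoxyphenyl)ethanol | COc1ccc(CCO)cc1OC
F3 | step 6 | 2-(3,4-dimethoxyphenyl)ethyl N,N-diisopropylcarbamate | COc1ccc(CCOC(=O)N(C(C)C)C(C)C)cc1OC
F4 | step 6 | (S)-[1-(N,N-diisopropylcarbamoyloxy)-2-(3,4-dimethoxyphenyl)ethyl]lithium (as its (−)-sparteine complex) | COc1ccc(C[C@H]([Li])OC(=O)N(C(C)C)C(C)C)cc1OC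
F5 | step 6 | lithium boronate complex of F4 and F1, (S) at the carbamate carbon | [Li+].COc1ccc(C[C@@H](OC(=O)N(C(C)C)C(C)C)[B-]2(/C(CO[Si](C)(C)C(C)(C)C)=C\c3ccc(O[Si](C(C)C)(C(C)C)C(C)C)c(OC)c3)OC(C)(C)C(C)(C)O2)cc1OC
F6 | step 7 | tert-butyl{[(2E,3R)-4-chloro-3-(3,4-dimethoxybenzyl)-2-[3-methoxy-4-(triisopropylsilyloxy)benzylidene]-4-(4,4,5,5-tetramethyl-1,3,2-dioxaborolan-2-yl)butyl]oxy}dimethylsilane (both C–Cl epimers) | COc1cc(/C=C(/CO[Si](C)(C)C(C)(C)C)[C@H](C(Cl)B2OC(C)(C)C(C)(C)O2)Cc2ccc(OC)c(OC)c2)ccc1O[Si](C(C)C)(C(C)C)C(C)C
F7 | step 9 | (2E,3R)-4-(3,4-dimethoxyphenyl)-3-(hydroxymethyl)-2-[3-methoxy-4-(triisopropylsilyloxy)benzylidene]butanoic acid | COc1cc(/C=C(/C(=O)O)[C@H](CO)Cc2ccc(OC)c(OC)c2)ccc1O[Si](C(C)C)(C(C)C)C(C)C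
F8 | step 10 | (2R,3E)-2-(3,4-dimethoxybenzyl)-3-(4-hydroxy-3-methoxybenzylidene)butane-1,4-diol | COc1cc(/C=C(/CO)[C@H](CO)Cc2ccc(OC)c(OC)c2)ccc1O
F9 | step 10 | (2R,3E)-3-(4-allyloxy-3-methoxybenzylidene)-2-(3,4-dimethoxybenzyl)butane-1,4-diol | COc1cc(/C=C(/CO)[C@H](CO)Cc2ccc(OC)c(OC)c2)ccc1OCC=C
F10 | step 10 | (3E,4R)-3-(4-allyloxy-3-methoxybenzylidene)-4-(3,4-dimethoxybenzyl)oxolan-2-one | COc1cc(/C=C2/C(=O)OC[C@@H]2Cc2ccc(OC)c(OC)c2)ccc1OCC=C
A1 | alternative 1 | 4,5-trans-3,3-dichloro-4-(3,4-dimethoxybenzyl)-5-(p-tolylthio)oxolan-2-one | O=C1O[C@@H](Sc2ccc(C)cc2)[C@H](Cc2ccc(OC)c(OC)c2)C1(Cl)Cl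
A2 | alternative 1 | 1,2-dimethoxy-4-[(E)-3-[(S)-p-tolylsulfinyl]prop-2-enyl]benzene | COc1ccc(C/C=C/[S@](=O)c2ccc(C)cc2)cc1OC
A3 | alternative 1 | dichloroketene | ClC(Cl)=C=O
A4 | alternative 2 | (3E,4R)-3-[4-(tert-butyldimethylsilyloxy)-3-methoxybenzylidene]-4-(3,4-dimethoxybenzyl)oxolan-2-one | COc1cc(/C=C2/C(=O)OC[C@@H]2Cc2ccc(OC)c(OC)c2)ccc1O[Si](C)(C)C(C)(C)C
A5 | alternative 2 | (R)-4-[4-(tert-butyldimethylsilyloxy)-3-methoxyphenyl]-2-(3,4-dimethoxybenzyl)but-3-yn-1-ol | COc1cc(C#C[C@H](CO)Cc2ccc(OC)c(OC)c2)ccc1O[Si](C)(C)C(C)(C)C
A6 | alternative 2 | carbon monoxide | [C-]#[O+]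
A7 | alternative 3 | (R)-4-(3,4-dimethoxybenzyl)oxolan-2-one | O=C1C[C@@H](Cc2ccc(OC)c(OC)c2)CO1
A8 | alternative 3 | 3-(3,4-dimethoxyphenyl)propyl diazoacetate | COc1ccc(CCCOC(=O)C=[N+]=[N-])cc1OC
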